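**Read in millimolar.** Turn the percents of the earlier runs into concentrations before reckoning anything, and then ask what each added process does to the number.

| flask | solid substrate | remark | time |
|---|---|---|---|
| zeta | 6.3 mM | run made earlier |  |
| eta | 9.7 mM | run made earlier |  |
| gamma | 21 mM | run made earlier |  |
| summer | 20 mM |  | 10 h |
| dawn | 5.0 mM |  | 10 h |

| run | time / h | target / % |
|---|---|---|
| zeta | 0.833 | 0 |
| zeta | 2.50 | 2.3 |
| zeta | 5.00 | 7.7 |
| zeta | 8.00 | 15.1 |
| zeta | 10.0 | 21.2 |
| eta | 0.833 | 0.5 |
| eta | 1.50 | 0.4 |
| eta | 3.00 | 1.8 |
| eta | 5.00 | 4.6 |
| eta | 10.0 | 13.6 |
| gamma | 0.833 | 0.5 |
| gamma | 1.50 | 0.4 |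
| gamma | 3.00 | 0.4 |
| gamma | 5.00 | 1.8 |
| gamma | 10.0 | 6.7 |

(each reading ± 0.3 percentage points)

- given per volume of solution although it is solid: solid substrate
- at the start none of the solid substrate is in solution
- what has only dissolved of solid substrate counts as not reacted

1. which one finishes higher in amount of target, in percent of the solid substrate charged ("neither" within 2 percentage points) (summer / dawn / neither)
2. amount of target at the end, in percent of the solid substrate charged, summer
3. amount of target at the end, in percent of the solid substrate charged, dawn

**Main step.** I began with one first-order step acting on the charge, which gives the same percent at a given time for any charge. The readings refuse that: at 10 h, zeta with 6.3 mM reached 21.2 %, but gamma with 21 mM reached less, 6.7 %.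

**Adding the solid.** Next I let the solid enter solution at a pace that ignores how much solid lies there, like a fixed feed into a tank (zero order in the charge). Then c_target at 10 h should match across runs. It reads 1.34 mM in zeta, 1.32 mM in eta and 1.41 mM in gamma, and the scatter on gamma is worth 0.0630 mM. So I took their mean, 1.35 mM, as the output, the c_target made by that time at the charges of these runs. Dividing by the charge gave me 6.77 % for summer and 27.0 % for dawn.

**Adding the lag.** Zeta's target grew by a factor of 2.75 between 5.00 h and 10.0 h, so I read a delay, as in two tanks in series. That delay sits inside each run's reading at 10 h, so the output stayed as it was.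

**Second round.** I put the answer back in. Dawn spends the output from 5.0 mM and keeps 3.65 mM, less than the 4.96 mM zeta kept. By this reckoning dawn stood outside the tested range, and I kept my figure with that caveat.

The forecast, which differs from my figures, named dawn, with 6.9 % for summer and 26 % for dawn, holding that “the rate does not depend on the charge”.

**Result.** The simulation put dawn higher, with 6.80 % for summer and 27.2 % for dawn.

    starting material ⇌ target + by-product (K = 0.0284 M, k = 0.191 h⁻¹)
    solid substrate ⇌ starting material, rate k2*(cs2 - [starting material]) while solid is left; crystals form when [starting material] > cs2 (solubility = 3.10 mM, k = 0.101 h⁻¹)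

**What it means.** The low solubility of starting material, which also sets how fast it dissolves, held summer down: the run without it reaches 65.5 % against 6.80 %. While solid lies there, the feed follows c_starting material and not the heap, and at 10.0 h that stood at 1.03 mM in summer and 1.03 mM in dawn, where 52.1 % of the charge was still solid. For the dawn flask charged with 12 mM, the output gives 11.2 %, and the computed result is 11.3 %.

Readings and results come from a simulation from invented constants.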